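## Structural features

The target is a cyclobutane in which C1 and C3 each carry a 4-methoxy-2-oxo-2H-pyran-6-yl ring, bonded through pyranone C6, and C2 and C4 each carry a 4-hydroxyphenyl ring, bonded through the arene ipso carbon. All four ring carbons are stereocentres and each stands next to two others. Like substituents are trans across the ring and each pyranone is cis to one aryl group and trans to the other (cis,trans,cis, the α-truxillate pattern), so the molecule has a centre of inversion and is achiral. The fragile parts are the two 4-methoxy-2-pyranones (enol lactones opened by hydroxide or alkoxide), the free phenols, and the C1–H and C3–H bonds, which sit next to an acyl or vinylogous acyl carbon at every stage and could epimerise. The real difficulty is to place four sp2 substituents on a strained ring in the head-to-tail cis,trans,cis arrangement and in no other regio- or stereoisomeric form. The key step exploits the fact that C1–C4 have exactly the configuration of the [2+2] photodimer of maleic anhydride. In that dimer every ring carbon bears one exocyclic carboxyl carbon; those on C2 and C4 are turned into the ipso carbons of two new six-membered carbocycles, with the future phenol oxygen at the para position. The carboxyl carbons on C1 and C3 are kept and later become C6 of the two pyranones, so no bond to a ring stereocentre is ever made or broken.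

## Logic of the disconnections

19 ⇒ 18. The first disconnection concerns the two phenolic O–Si bonds of 18. The phenols must be masked while strongly basic carbon nucleophiles are in use, and a silyl ether leaves under conditions that the enol lactones tolerate. Nothing is gained in skeleton, but all acidic protons are removed from the endgame. The forward step must desilylate without opening a pyranone, which calls for buffered fluoride at low temperature.

18 ⇒ 14 + 15. In each pyranone the C5–C6 bond and the O1–C2 bond are cut, four bonds in all. C6 then is an acyl carbon on a ring stereocentre, and the other five ring atoms with the methoxy group are found intact in 15, of which two molecules are needed. Both heterocycles disappear at once and a symmetrical diamide remains. The forward step demands reaction through the γ-carbon of 16, no deprotonation of the cyclobutane C–H bonds, and a geometry in 17 that lets the enol oxygen reach the ester; the E configuration of 15 provides that geometry.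

14 ⇒ 12 ⇒ 10. Two amide C–N bonds and then the O–Si bonds are cut; these are functional-group changes only. They lead to 10, in which the four substituents are at their simplest. The forward steps must activate two hindered acids without passing through a ketene, and must free the acids of 11 while the aryl silyl ethers stay.

10 ⇒ 9 ⇒ 8. Here the arenes are taken apart. In the retro direction each ipso carbon is joined to the oxygen of the cis-neighbouring carboxyl group (9), and then four C=C bonds are saturated (8). This replaces the more obvious plan of acid dehydration followed by dehydrogenation. A tertiary carbinol with a carboxylic acid cis on the next ring carbon cannot be expected to dehydrate to a cyclohexene under acid, because the five-membered lactone is the thermodynamic sink. The lactone is therefore accepted and used as the leaving group in the reductive aromatisation of a quinol ester. The gain is that two phenol rings become two plain cyclohexanones. The forward steps demand dehydrogenation on both sides of each ketone and a reduction that breaks the C–O bond instead of saturating the dienone.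

8 ⇒ 7. The two lactone C–O bonds are cut and the ketones are returned to ketals. This exposes the hydroxy acid that a double organometallic addition can make. The forward step needs acid strong enough for ketal hydrolysis and lactonisation but too mild to ionise the tertiary C–O bond, since loss of a proton from the ring carbon would erase a stereocentre.

7 ⇒ 2 + 5. Both C–C bonds at each carbinol carbon are cut, four bonds and two rings in all. Each carbinol carbon then has the oxidation level of an ester, and the other five ring carbons, with the masked oxygen in the middle, form one bifunctional nucleophile, so that two molecules of 5 are needed for one molecule of 2. Two carbocycles vanish and a half-ester remains whose four stereocentres already have the configuration of 19. The forward step demands double addition at each ester with no attack on the acids, addition faster than enolisation, and no bridging of two esters by one molecule of 5.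

5 ⇒ 4 ⇒ 3. Two C–Mg bonds and then the two ketal C–O bonds are cut, which reaches a commercial dichloro ketone. The forward demand is magnesium insertion at a temperature at which the γ-alkoxy organometallic does not collapse by 1,3-elimination.

2 ⇒ 1. The two ester C–O bonds are cut and each acid/ester pair is closed to an anhydride. 1 is a bulk photodimer that fixes all four stereocentres. The forward ring opening has no regiocontrol, so 2 must be separated from its head-to-head isomer, and this is done at the cheapest point of the route.

## Other disconnections considered

Alternative 1: The cut is at the two cyclobutane–aryl bonds. In the forward step Pd(OAc)2 with AgOAc would arylate the two ring methylenes of the trans diamide A2 with two molecules of the aryl iodide A3 to give A1. Each C–H bond is activated through a five-membered palladacycle of divalent palladium held by a quinolin-8-yl amide.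
- In its favour: the route is short, the arene arrives with its oxygen in place, and each palladacycle delivers the aryl group cis to the amide that directs it. On step count and on redox economy this alternative is better than the chosen plan, which builds the arenes through saturated rings.
- Against it here: the α pattern needs the first aryl group cis to one amide and the second cis to the other. Each amide has a cis hydrogen on both methylenes, so after the first arylation the same amide can deliver the second aryl group to the same face. The other amide can also reach the now tertiary benzylic C–H. Nothing in A2 favours the required course. The two hindered auxiliaries must then be removed under forcing conditions before the acyl carbons can be used.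
- Comparison: the chosen plan takes all four stereocentres from one dimer whose configuration is settled before any valuable material exists, so it is better on stereochemical security. Both plans use known reaction types and both need the same pyranone annulation afterwards, so on mechanism and on the endgame they are equal.

Alternative 2: The cut is at C5–C6 and O1–C2 of both pyranones. The forward step is the double γ-acylation of 16 by 14 and lactonisation to A4, which is the same compound as 18. This is the endgame of the chosen route (step 10), so on mechanism and on the risks of that step (γ-selectivity, epimerisation next to the ketone) the two are equal. The difference lies in the origin of the truxillic core. If 10 were made by solid-state [2+2] photodimerisation of A5, the whole synthesis would take about five steps.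
- In its favour: that is clearly better than the chosen plan on step economy, and it needs no dearomatised intermediates.
- Against it: the regio- and stereochemical outcome would depend on the head-to-tail packing of a crystal, which is a property of a solid phase and of its polymorph, not of the molecule. Conversion is limited by the lattice. In solution the same cycloaddition would compete with E/Z isomerisation and give mixtures.
- Comparison: the chosen plan also starts from a photodimer, but a commodity one of established configuration, and pays for this with the longer arene construction.

Alternative 3: The cut is at one cyclobutane C–C bond between an ester-bearing and an aryl-bearing carbon, traced back by insertion of NH to the pyrrolidine A7. In the forward step PhI(OAc)2 and ammonium carbamate would aminate the ring nitrogen to a 1,1-diazene. Loss of dinitrogen and collapse of the 1,4-biradical would give A6.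
- In its favour: pyrrolidines of this substitution pattern are assembled in one [3+2] cycloaddition of an azomethine ylide with a cinnamate, and the contraction is a known reaction type that can keep relative configuration.
- Against it here: A6 requires A7 with the C2 ester trans to the C5 aryl group (2,3-cis, 3,4-trans, 4,5-cis). This is not the 2,5-cis arrangement that metal-bound ylides normally deliver with E-cinnamates. The biradical would be stabilised at both ends (benzylic and α to an ester), so bond rotation and β-scission into two cinnamate molecules should compete with ring closure. The enantiocontrol that the cycloaddition can offer is of no use for an achiral target.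
- Comparison: on step count this alternative is about equal to the chosen plan or slightly shorter, and both end with the same conversion of a 1,3-dicarboxyl derivative into the pyranones. On stereochemical security the chosen plan is better, because it never places a radical or an ion on a ring stereocentre.

Key step: step 4

Remark on the chemistry: the target is taken as the centrosymmetric, achiral diastereomer that its descriptors encode; 1, 2, 7 and 19 all carry the same cis,trans,cis relative configuration, so only relative configuration has to be controlled.

Step 1
Reactants: 1 cis,trans,cis-cyclobutane-1,2,3,4-tetracarboxylic 1,2:3,4-dianhydride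
Product: 2 (1α,2α,3β,4β)-2,4-bis(methoxycarbonyl)cyclobutane-1,3-dicarboxylic acid
Conditions: MeOH, reflux; crystallisation from EtOAc
Reagents that add atoms: methanol (two molecules), CO
Why: Alcoholysis of a cyclic anhydride: each anhydride ring should open once and stop at the half-ester, and no bond to a ring carbon is broken, so the cis,trans,cis configuration is retained. Two regioisomers are expected, and the centrosymmetric head-to-tail isomer 2 should be the less soluble one and be separable by crystallisation.

Step 2
Reactants: 3 1,5-dichloropentan-3-one
Product: 4 2,2-bis(2-chloroethyl)-1,3-dioxolane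
Conditions: HOCH2CH2OH, TsOH·H2O (cat.), PhMe, reflux (Dean–Stark)
Reagents that add atoms: ethylene glycol, OCCO
Why: Acid-catalysed ketalisation with azeotropic removal of water; the acidic medium avoids the base-induced loss of HCl to which β-chloro ketones are prone.

Step 3
Reactants: 4 2,2-bis(2-chloroethyl)-1,3-dioxolane
Product: 5 2,2-bis[2-(chloromagnesio)ethyl]-1,3-dioxolane (titrated THF solution)
Conditions: Mg turnings (activated with iBu2AlH, 1 mol%), THF, 30–35 °C, slow addition of 4
Reagents that add atoms: magnesium (two atoms), [Mg]
Why: Grignard reagent formation by insertion of magnesium into the two primary C–Cl bonds; γ-alkoxy Grignard reagents of this kind are usable if kept near room temperature, and dilution should limit Wurtz coupling.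

Step 4
Reactants: 2 (1α,2α,3β,4β)-2,4-bis(methoxycarbonyl)cyclobutane-1,3-dicarboxylic acid; 5 2,2-bis[2-(chloromagnesio)ethyl]-1,3-dioxolane (two molecules, one for each ester)
Product: 7 (1α,2α,3β,4β)-2,4-bis(8-hydroxy-1,4-dioxaspiro[4.5]decan-8-yl)cyclobutane-1,3-dicarboxylic acid, via bis(chloromagnesium) dicarboxylate 6 (not isolated)
Conditions: 2, iPrMgCl·LiCl (2.0 equiv), THF, −40 °C; cannulate into 5 (2.4 equiv), THF, −30 → 0 °C; cold 1 M aq. HCl to pH 3
Reagents that add atoms: a second molecule of 2,2-bis[2-(chloromagnesio)ethyl]-1,3-dioxolane 5, Cl[Mg]CCC1(CC[Mg]Cl)OCCO1
Why: iPrMgCl·LiCl first turns both acids into the chloromagnesium carboxylates 6, which LiCl should keep in solution and whose carbonyl groups are deactivated as anions, so that no carbanion of 5 is spent as a base. One C–Mg bond of a molecule of 5 then adds to a methyl ester, the tetrahedral intermediate loses methoxide, and the second C–Mg bond of the same molecule adds to the ketone so formed; this happens once at each ester, so two molecules of 5 are consumed per molecule of 2. The closest known reaction type is the annulation of esters, lactones and anhydrides with 1,4- and 1,5-bis-Grignard reagents to 1-substituted cycloalkanols; the ketal in the chain is a spectator. Each of the two rings closes by a 6-exo-trig attack of carbon on the ketone carbonyl, which makes the second C–C bond at the former carboxyl carbon. No stereocentre is created, because each carbinol carbon carries two identical ring arms, and the ketal carbon ends up para to it. The step needs attack at the esters only and addition faster than enolisation: the anionic carboxylates secure the first, and the intramolecular second addition, the low temperature and the strain of an enolate exocyclic to a cyclobutane secure the second. Each ester has a carboxylate, not a second ester, as its cis neighbour, so the new alkoxide finds no electrophile to attack during the addition, and adding 6 to an excess of 5 should keep one reagent molecule from bridging two esters. No bond to a ring carbon is made or broken, so the configuration of 2 should be carried into 7, which is used crude because any lactonisation on work-up is completed in step 5.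

Step 5
Reactants: 7 (1α,2α,3β,4β)-2,4-bis(8-hydroxy-1,4-dioxaspiro[4.5]decan-8-yl)cyclobutane-1,3-dicarboxylic acid
Product: 8 head-to-tail bis-spirolactone diketone: cis,trans,cis-4,9-dioxatricyclo[5.3.0.0(2,6)]decane-3,8-dione spiro-linked at C5 and at C10 to C1 of a 4-oxocyclohexane ring
Conditions: 2 M aq. HCl, THF, 45 °C
Reagents that add atoms: water, O
Why: Acid-catalysed ketal hydrolysis and γ-lactonisation: each tertiary carbinol has one cis-vicinal carboxylic acid and should close a cis-fused five-membered lactone (5-exo-trig acyl substitution), the sink that an attempted acid dehydration would reach in any case. The neutral, centrosymmetric bis-lactone should be easy to purify, and mild aqueous acid avoids ionising the tertiary C–O bond toward an alkylidenecyclobutane.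

Step 6
Reactants: 8 head-to-tail bis-spirolactone diketone
Product: 9 head-to-tail bis-spirolactone bis(cyclohexa-2,5-dienone): the same dilactone core spiro-linked at C5 and at C10 to C1 of a 4-oxocyclohexa-2,5-diene ring
Conditions: 2-iodoxybenzoic acid (IBX, 8–10 equiv), DMSO/PhF, 80 °C
Reagents that add atoms: none
Why: IBX-mediated α,β-dehydrogenation of ketones, run with excess oxidant so that both sides of each 4,4-disubstituted cyclohexanone are desaturated to the cross-conjugated dienone. Lactones are not enolised under these conditions, so the ring C–H bonds should be left alone.

Step 7
Reactants: 9 head-to-tail bis-spirolactone bis(cyclohexa-2,5-dienone)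
Product: 10 (1α,2α,3β,4β)-2,4-bis(4-hydroxyphenyl)cyclobutane-1,3-dicarboxylic acid
Conditions: Zn dust, AcOH/THF, rt
Reagents that add atoms: none
Why: Dissolving-metal reductive aromatisation of a quinol ester: two-electron reduction of each 4-acyloxycyclohexa-2,5-dienone expels the carboxylate from the quaternary carbon and leaves a phenol, the same C–O cleavage by which para-quinol acetates are turned into phenols. The bond broken is exocyclic to the cyclobutane, so the four stereocentres are untouched.

Step 8
Reactants: 10 (1α,2α,3β,4β)-2,4-bis(4-hydroxyphenyl)cyclobutane-1,3-dicarboxylic acid
Product: 12 (1α,2α,3β,4β)-2,4-bis[4-(tert-butyldimethylsilyloxy)phenyl]cyclobutane-1,3-dicarboxylic acid, via tetrakis(tert-butyldimethylsilyl) derivative 11 (not isolated)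
Conditions: TBSCl, imidazole, DMF, rt; then AcOH/THF/H2O, rt
Reagents that add atoms: tert-butyldimethylsilyl chloride (TBSCl; two silyl groups stay in 12), CC(C)(C)[Si](C)(C)Cl
Why: Silylation of phenols and acids with a silyl chloride and imidazole, followed by selective hydrolysis of the two labile silyl esters under mild aqueous acid, which aryl silyl ethers tolerate.

Step 9
Reactants: 12 (1α,2α,3β,4β)-2,4-bis[4-(tert-butyldimethylsilyloxy)phenyl]cyclobutane-1,3-dicarboxylic acid
Product: 14 (1α,2α,3β,4β)-2,4-bis[4-(tert-butyldimethylsilyloxy)phenyl]-N,N'-dimethoxy-N,N'-dimethylcyclobutane-1,3-dicarboxamide, via bis(acyl imidazolide) 13 (not isolated)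
Conditions: 1,1'-carbonyldiimidazole (CDI), CH2Cl2, rt; then MeNHOMe·HCl, rt
Reagents that add atoms: N,O-dimethylhydroxylamine hydrochloride (two molecules), CNOC.Cl
Why: Activation of the acids as acyl imidazolides and aminolysis by N,O-dimethylhydroxylamine; no strong base and no acid chloride (ketene) is involved, so the α-stereocentres should not epimerise.

Step 10
Reactants: 14 the bis(N-methoxy-N-methylamide) from step 9; 15 methyl (E)-3-methoxybut-2-enoate (two molecules, one for each amide)
Product: 18 6,6'-{(1α,2α,3β,4β)-2,4-bis[4-(tert-butyldimethylsilyloxy)phenyl]cyclobutane-1,3-diyl}bis(4-methoxy-2H-pyran-2-one), via lithium dienolate 16 (not isolated), via bis(keto ester) 17 (not isolated)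
Conditions: 15, LiN(iPr)2, THF, −78 °C; then 14, −78 → 0 °C; cold 0.5 M aq. HCl; then DBU (cat.), PhMe, 70 °C
Reagents that add atoms: a second molecule of methyl (E)-3-methoxybut-2-enoate 15, CO/C(C)=C/C(=O)OC
Why: Two-directional vinylogous Claisen condensation: LiN(iPr)2 removes a γ-proton of 15, and the dienolate 16 is acylated at its γ-carbon by each N-methoxy-N-methylamide through a chelated tetrahedral intermediate that prevents over-addition. After hydrolysis to 17, DBU enolises each ketone toward the doubly activated methylene and the enol oxygen closes the pyranone on the cis-disposed ester (6-exo-trig acyl substitution with loss of methanol). The cyclobutane C–H bonds are far less acidic than that methylene, and the present configuration is the more stable of the two that epimerisation could reach, so it should be kept.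

Step 11
Reactants: 18 the bis(tert-butyldimethylsilyl) ether from step 10
Product: 19 6,6'-[(1α,2α,3β,4β)-2,4-bis(4-hydroxyphenyl)cyclobutane-1,3-diyl]bis(4-methoxy-2H-pyran-2-one)
Conditions: Bu4NF, AcOH, THF, 0 °C
Reagents that add atoms: none
Why: Fluoride-induced cleavage of the aryl silyl ethers; acetic acid buffers the phenoxide and the fluoride so that the base-sensitive methoxypyranones are not opened.

## Compound list

1 | cis,trans,cis-cyclobutane-1,2,3,4-tetracarboxylic 1,2:3,4-dianhydride | O=C2[C@H]1[C@H](C3=O)[C@H](C(=O)O3)[C@H]1C(=O)O2 | starting material
2 | (1α,2α,3β,4β)-2,4-bis(methoxycarbonyl)cyclobutane-1,3-dicarboxylic acid | OC(=O)[C@H]1[C@H](C(=O)OC)[C@H](C(O)=O)[C@H]1C(=O)OC | intermediate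
3 | 1,5-dichloropentan-3-one | ClCCC(=O)CCCl | starting material
4 | 2,2-bis(2-chloroethyl)-1,3-dioxolane | ClCCC1(CCCl)OCCO1 | intermediate
5 | 2,2-bis[2-(chloromagnesio)ethyl]-1,3-dioxolane | Cl[Mg]CCC1(CC[Mg]Cl)OCCO1 | intermediate
6 | bis(chloromagnesium) salt of 2 | Cl[Mg]OC(=O)[C@H]1[C@H](C(=O)OC)[C@H](C(=O)O[Mg]Cl)[C@H]1C(=O)OC | intermediate (not isolated)
7 | (1α,2α,3β,4β)-2,4-bis(8-hydroxy-1,4-dioxaspiro[4.5]decan-8-yl)cyclobutane-1,3-dicarboxylic acid | OC(=O)[C@H]1[C@H](C2(O)CCC3(CC2)OCCO3)[C@H](C(=O)O)[C@H]1C1(O)CCC2(CC1)OCCO2 | intermediate
8 | head-to-tail bis-spirolactone diketone (cis,trans,cis-4,9-dioxatricyclo[5.3.0.0(2,6)]decane-3,8-dione, 5,10-dispiro-linked to two 4-oxocyclohexane rings) | O=C2[C@H]1[C@H](C3(CCC(=O)CC3)O4)[C@H](C4=O)[C@H]1C5(CCC(=O)CC5)O2 | intermediate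
9 | head-to-tail bis-spirolactone bis(cyclohexa-2,5-dienone) (same core, 5,10-dispiro-linked to two 4-oxocyclohexa-2,5-diene rings) | O=C2[C@H]1[C@H](C3(C=CC(=O)C=C3)O4)[C@H](C4=O)[C@H]1C5(C=CC(=O)C=C5)O2 | intermediate
10 | (1α,2α,3β,4β)-2,4-bis(4-hydroxyphenyl)cyclobutane-1,3-dicarboxylic acid (4,4'-dihydroxy-α-truxillic acid) | OC(=O)[C@H]1[C@H](c2ccc(O)cc2)[C@H](C(=O)O)[C@H]1c1ccc(O)cc1 | intermediate
11 | bis(tert-butyldimethylsilyl) ester of 12 (tetrakis-silyl derivative of 10) | CC(C)(C)[Si](C)(C)OC(=O)[C@H]1[C@H](c2ccc(O[Si](C)(C)C(C)(C)C)cc2)[C@H](C(=O)O[Si](C)(C)C(C)(C)C)[C@H]1c1ccc(O[Si](C)(C)C(C)(C)C)cc1 | intermediate (not isolated)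
12 | (1α,2α,3β,4β)-2,4-bis[4-(tert-butyldimethylsilyloxy)phenyl]cyclobutane-1,3-dicarboxylic acid | OC(=O)[C@H]1[C@H](c2ccc(O[Si](C)(C)C(C)(C)C)cc2)[C@H](C(=O)O)[C@H]1c1ccc(O[Si](C)(C)C(C)(C)C)cc1 | intermediate
13 | bis(acyl imidazolide) of 12 | O=C(n1ccnc1)[C@H]1[C@H](c2ccc(O[Si](C)(C)C(C)(C)C)cc2)[C@H](C(=O)n2ccnc2)[C@H]1c1ccc(O[Si](C)(C)C(C)(C)C)cc1 | intermediate (not isolated)
14 | (1α,2α,3β,4β)-2,4-bis[4-(tert-butyldimethylsilyloxy)phenyl]-N,N'-dimethoxy-N,N'-dimethylcyclobutane-1,3-dicarboxamide | CON(C)C(=O)[C@H]1[C@H](c2ccc(O[Si](C)(C)C(C)(C)C)cc2)[C@H](C(=O)N(C)OC)[C@H]1c1ccc(O[Si](C)(C)C(C)(C)C)cc1 | intermediate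
15 | methyl (E)-3-methoxybut-2-enoate | CO/C(C)=C/C(=O)OC | starting material
16 | lithium 1,3-dimethoxybuta-1,3-dien-1-olate (γ-deprotonated 15; enolate geometry not defined) | C=C(OC)C=C(OC)O[Li] | intermediate (not isolated)
17 | dimethyl (2E,2'E)-5,5'-{(1α,2α,3β,4β)-2,4-bis[4-(tert-butyldimethylsilyloxy)phenyl]cyclobutane-1,3-diyl}bis(3-methoxy-5-oxopent-2-enoate) | CO/C(=C/C(=O)OC)CC(=O)[C@H]1[C@H](c2ccc(O[Si](C)(C)C(C)(C)C)cc2)[C@H](C(=O)C/C(OC)=C\C(=O)OC)[C@H]1c1ccc(O[Si](C)(C)C(C)(C)C)cc1 | intermediate (not isolated)
18 | 6,6'-{(1α,2α,3β,4β)-2,4-bis[4-(tert-butyldimethylsilyloxy)phenyl]cyclobutane-1,3-diyl}bis(4-methoxy-2H-pyran-2-one) | COc1cc(=O)oc(c1)[C@H]2[C@H](c3ccc(O[Si](C)(C)C(C)(C)C)cc3)[C@H](c3cc(OC)cc(=O)o3)[C@H]2c2ccc(O[Si](C)(C)C(C)(C)C)cc2 | intermediate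
19 | 6,6'-[(1α,2α,3β,4β)-2,4-bis(4-hydroxyphenyl)cyclobutane-1,3-diyl]bis(4-methoxy-2H-pyran-2-one) | COc1cc(=O)oc([C@H]2[C@H](c3ccc(O)cc3)[C@H](c3cc(OC)cc(=O)o3)[C@H]2c2ccc(O)cc2)c1 | target

## Step count and least certain steps

Total: 11 steps. Longest linear sequence: 10 steps (steps 2, 3 and 4–11, from 3). Step 1, which makes 2 from 1, is a one-step branch that joins at step 4.

The key step (step 4) is the least certain. Three things could go wrong.
- The strongly basic reagent could enolise an ester, or the intermediate cyclobutyl ketone, instead of adding. That would epimerise a ring carbon or return starting material.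
- The magnesium carboxylate could precipitate and stall the addition.
- One reagent molecule could bridge two substrate molecules.

The fallback changes the electrophile from the half-ester to the anhydride. It sets out from 1 and 5. Direct annulation of both anhydride rings of 1 with two molecules of 5 (each ring opened by one C–Mg bond, the keto carboxylate captured by the second), followed by acid work-up, should give the head-to-tail bis-ketal bis-spirolactone F1 together with its head-to-head regioisomer F2. Regiochemistry would then be settled by separating the centrosymmetric F1 instead of by separating 2. Aqueous HCl in THF converts F1 into 8, where the fallback rejoins the route.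

Step 3 could fail through decomposition of the γ-alkoxy organomagnesium during the slow insertion into a primary C–Cl bond. The expected pathways are 1,3-elimination to a cyclopropane with opening of the dioxolane, and Wurtz coupling. The fallback sets out from 4. Reductive lithiation with lithium powder and catalytic 4,4'-di-tert-butylbiphenyl in THF at −78 °C should give 2,2-bis(2-lithioethyl)-1,3-dioxolane F3 at a temperature at which it is stable. Transmetalation with MgCl2 returns to 5.

Step 6 could stall at the enone stage on one or more of the four positions, or the material could degrade under prolonged heating with a large excess of oxidant, because four dehydrogenations are required in one operation. The fallback sets out from 8. α,α'-Bromination of both ketones (Br2, AcOH) should give the bis(3,5-dibromo-4-oxocyclohexane) bis-spirolactone F4 as a mixture of diastereomers at the bromine-bearing carbons. Fourfold dehydrobromination with Li2CO3 and LiBr in DMF at 120 °C returns to 9.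

Step 10 has four weak points.
- Acylation of the dienolate at its α-carbon instead of its γ-carbon.
- Sluggish attack on the hindered amides.
- Incomplete ring closure of 17.
- Partial loss of the aryl silyl groups to the methanol/DBU formed during lactonisation; this is harmless, since step 11 removes them anyway.

The fallback sets out from 14 and builds the pyranone at the 4-hydroxy level. The dianion of methyl acetoacetate (NaH, then n-BuLi) is acylated by 14 to give the bis(3,5-dioxo ester) F5. DBU closes this to the bis(4-hydroxy-2-pyranone) F6. O-Methylation with dimethyl sulfate and K2CO3 in dry acetone returns to 18.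

## Further compounds

F1 | step 4 | head-to-tail bis-ketal bis-spirolactone (8 with both ketones as ethylene ketals) | O=C2[C@H]1[C@H](C3(CCC6(CC3)OCCO6)O4)[C@H](C4=O)[C@H]1C5(CCC7(CC5)OCCO7)O2
F2 | step 4 | head-to-head bis-ketal bis-spirolactone (regioisomer of F1, racemic) | O=C2[C@H]1[C@H](C4=O)[C@H](C3(CCC6(CC3)OCCO6)O4)[C@H]1C5(CCC7(CC5)OCCO7)O2
F3 | step 3 | 2,2-bis(2-lithioethyl)-1,3-dioxolane | [Li]CCC1(CC[Li])OCCO1
F4 | step 6 | bis(3,5-dibromo-4-oxocyclohexane) analogue of 8 (mixture of diastereomers at the CHBr carbons) | O=C2[C@H]1[C@H](C3(CC(Br)C(=O)C(Br)C3)O4)[C@H](C4=O)[C@H]1C5(CC(Br)C(=O)C(Br)C5)O2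
F5 | step 10 | dimethyl 5,5'-{(1α,2α,3β,4β)-2,4-bis[4-(tert-butyldimethylsilyloxy)phenyl]cyclobutane-1,3-diyl}bis(3,5-dioxopentanoate) | COC(=O)CC(=O)CC(=O)[C@H]1[C@H](c2ccc(O[Si](C)(C)C(C)(C)C)cc2)[C@H](C(=O)CC(=O)CC(=O)OC)[C@H]1c1ccc(O[Si](C)(C)C(C)(C)C)cc1
F6 | step 10 | 6,6'-{(1α,2α,3β,4β)-2,4-bis[4-(tert-butyldimethylsilyloxy)phenyl]cyclobutane-1,3-diyl}bis(4-hydroxy-2H-pyran-2-one) | Oc1cc(=O)oc(c1)[C@H]2[C@H](c3ccc(O[Si](C)(C)C(C)(C)C)cc3)[C@H](c3cc(O)cc(=O)o3)[C@H]2c2ccc(O[Si](C)(C)C(C)(C)C)cc2
A1 | alternative 1 | 2,4-bis(4-triisopropylsilyloxyphenyl)-N,N'-di(quinolin-8-yl)cyclobutane-1,3-dicarboxamide, α configuration | O=C(Nc1cccc2cccnc12)[C@H]1[C@H](c2ccc(O[Si](C(C)C)(C(C)C)C(C)C)cc2)[C@H](C(=O)Nc2cccc3cccnc23)[C@H]1c1ccc(O[Si](C(C)C)(C(C)C)C(C)C)cc1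
A2 | alternative 1 | trans-N,N'-di(quinolin-8-yl)cyclobutane-1,3-dicarboxamide | O=C(Nc1cccc2cccnc12)[C@H]1C[C@H](C(=O)Nc2cccc3cccnc23)C1
A3 | alternative 1 | (4-iodophenoxy)triisopropylsilane | CC(C)[Si](Oc1ccc(I)cc1)(C(C)C)C(C)C
A4 | alternative 2 | bis(tert-butyldimethylsilyl) ether of the target (identical with 18) | COc1cc(=O)oc(c1)[C@H]2[C@H](c3ccc(O[Si](C)(C)C(C)(C)C)cc3)[C@H](c3cc(OC)cc(=O)o3)[C@H]2c2ccc(O[Si](C)(C)C(C)(C)C)cc2
A5 | alternative 2 | (E)-4-hydroxycinnamic acid | OC(=O)/C=C/c1ccc(O)cc1
A6 | alternative 3 | dimethyl 4,4'-diacetoxy-α-truxillate | COC(=O)[C@H]1[C@H](c2ccc(OC(C)=O)cc2)[C@H](C(=O)OC)[C@H]1c1ccc(OC(C)=O)cc1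
A7 | alternative 3 | dimethyl 3,5-bis(4-acetoxyphenyl)pyrrolidine-2,4-dicarboxylate, 2,3-cis, 3,4-trans, 4,5-cis (racemic) | COC(=O)[C@@H]1[C@H](c2ccc(OC(C)=O)cc2)[C@@H](C(=O)OC)[C@@H](c2ccc(OC(C)=O)cc2)N1
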